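## Structural features

The target is a C37 nor-carotenoid-type butenolide with four rings (carotenoid locants are used throughout). Ring A is a (3'R)-3'-hydroxycyclohexene whose C6' carries the C7'≡C8' triple bond; the alkyne runs into an all-E tetraene (C9'=C10', C11'=C12', C15'=C15, C14=C13) that ends at the exocyclic (Z)-C11=C12 bond of the γ-ylidenebutenolide ring B (ring oxygen on C11, C10=C9, lactone carbonyl C19). C9, the α-carbon of ring B, is bonded directly to C8 of ring C, a 2,5-dihydrofuran (O, C5, C6=C7, C8) fused through C5–C6 to the cyclohexane ring D. Rings C and D carry three stereocentres: C3 (S, secondary OH), the quaternary ether carbon C5 (R) and C8 (R). C3 and C5 are 1,3-related on ring D with their oxygens trans; C5 and C8 are 1,3-related across the ring oxygen with the C8 substituent anti to the C5 methyl. C3' (R) on ring A is remote. Fragile elements are the ylidenebutenolide (bases, nucleophiles, light), the polyenyne (acid, light, oxygen) and the C5–O and C8–O bonds, both allylic to C6=C7. The real difficulty is ring C: a trisubstituted C6=C7 alkene wedged between the quaternary carbons C1 and C5, with C5 and C8 in a fixed relationship and a carbon substituent on C8 that must become C9 of ring B. The key step exploits this alkene: C6 and C7 are the two carbons a sulfonyl group bridges in a six-membered 1,4-oxathiane (O, C5, C6, S, C7, C8) that already holds C5, the ring oxygen and C8, so loss of SO2 joins C6 to C7 and contracts that ring to ring C.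

## Logic of the disconnections

36 from 35: only the two O–Si bonds are cut. Both secondary hydroxyls stay masked as one kind of silyl ether until the end, so the last step is a single mild fluoride treatment. The demand is that the ylidenebutenolide, the polyenyne and the allylic ethers survive it.

35 from 26 and 33: the central disubstituted C15=C15' bond is cut. This is the most convergent cut of the chain, it joins two halves of similar size, and it needs only a short, cold exposure of the base-sensitive butenolide aldehyde to a stabilised sulfonyl carbanion. The forward olefination must give, or be correctable to, the E-alkene.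

33 back through 32, 31, 30 and 28 to 27, and 27 to 3 and 17: the C11'=C12' bond (phosphonate olefination with 29) and the C6'–C7' bond (sp2–sp coupling) are cut. Ring A then comes from the same enol triflate 3 that serves ring D, and the C8'–C11' enyne is bought with its E geometry in place. The coupling must work on a tetrasubstituted, hindered enol triflate.

26 back through 25 and 24 to 23: the C9–C19 and C19–O bonds of ring B are cut (CO as C19). A single carbonylative lactonization then makes ring B and the C11=C12 bond from a ketone. The forward step needs a (Z)-β-iodoenone with an enolisable C12 methylene. 23 is cut to 22 (C9–I) and 22 through 21 to 16 and 20 (C10–C11), which leaves a terminal alkyne on C8 as the only handle ring C must carry.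

16 from 15, and 15 from 12: the C6–C7 bond is cut and SO2 is re-inserted between the two carbons. Ring C with its hindered alkene is thereby traded for a saturated six-membered O,S-ring in which C5 and C8 already have their final configuration and no alkene has to be placed regioselectively. The forward contraction must halogenate and deprotonate α to sulfur without losing the β-oxygen.

12 from 11, and 11 through 10 and 9 to 7 and 8: the O–C8 bond (conjugate addition of the C5 hydroxyl to a vinyl sulfone) and the C7–C8 bond (sulfone aldol, then elimination) are cut. The ring oxygen is therefore already in place on C5 as a free tertiary alcohol, and C8 is set by a reversible 6-endo-trig addition that should favour the equatorial ethynyl epimer, which is the one required. A one-step annulation in which a hydroxyl carried on the sulfur electrophile captures a thiiranium ion at C5 was rejected. Nucleophile and departing sulfur would sit in the same forming six-membered ring, the backside of C5 cannot be reached, and neither the anti course nor the C5 configuration could be relied on.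

7 from 6, and 6 from 4: the C6–S and C5–O bonds are cut, an anti addition of "MeS+" and water across C5=C6. The S-methyl carbon is the future C7. The demand is Markovnikov, trans-diaxial opening on the face that puts oxygen anti to the C3 silyloxy group.

4 from 3, 3 from 2, 2 from 1; 20 from 18, 18 from 17: 3 is reduced at C6 (C–O to C–H) and arises from the enolate of 2, which can form only toward C5. The C3 and C3' centres of both halves are thus bought in 1, and the C6 methyl stereocentre of 1 is discarded. 20 is the anti-Markovnikov hydration product of the alkyne of 18.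

## Other disconnections considered

Alternative 1: The O–C8 bond of ring C is cut. In the forward sense the allenol A2 (C5–OH, C6=C7=C8 allene, butenolide on C8) would be treated with Ph3PAuCl/AgOTf (monovalent gold). The tertiary hydroxyl adds to the allene terminus in a 5-endo cyclisation, the axis is converted into the C8 centre, and protodeauration leaves C6=C7, giving A1.
- In its favour: the ring and the alkene form in one neutral, catalytic event at about room temperature. No extrusion and no base are involved. Allenols of this kind are reachable by anti-SN2' hydride opening of a 5,6-epoxy-7-yne.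
- Against it here: the C8 configuration can be no purer than the allene, and the allene no purer than the facial selectivity of the preceding epoxidation. Cationic gold can erode an allene axis. The butenolide is a second Lewis-basic and electrophilic site. A1 still lacks the C11 substituent, so the ylidene must be built afterwards by γ-functionalisation and stereoselective elimination.
- Comparison: on step count to ring C and on mildness Alternative 1 is the better plan. On mechanism it is the equal of the chosen one, a stereospecific transfer against a thermodynamically set centre. The chosen plan is preferred because none of its stereocentres depends on isolating a single allene diastereomer, and because it delivers the C8 alkyne from which ring B is built with its ylidene in one step.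

Alternative 2: The O–C5 bond is cut. The (Z)-dienone A4 would cyclise under a bifunctional cinchona amine–squaramide catalyst by 5-exo-trig oxa-Michael addition of the C8 hydroxyl to C5, giving A3 with the C6=C7 alkene already present.
- In its favour: ring D comes from an inexpensive achiral isophorone-type ketone. The step is an isomerisation with no waste. No sulfur chemistry is needed.
- Against it here: the quaternary C5 ether must be created by catalyst control at a β,β-disubstituted cross-conjugated dienone, a slow and reversible addition. A4 must keep its Z exocyclic geometry against isomerisation through the dienol or dienamine. The resident C8 centre makes only one catalyst antipode matched. The C3 ketone of A3 must then be reduced to the 3,5-trans alcohol. The β-alkoxy ketone can revert under base.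
- Comparison: on raw-material cost and atom economy Alternative 2 is better, and on convergence it is equal. The chosen plan is more secure stereochemically: C3 is purchased, C5 comes from a trans-diaxial addition and C8 from an equilibrium, so no centre rests on a catalyst–substrate match. Step count to the silylated ethynyl bicycle is comparable once ketone reduction and protection are added.

Alternative 3: The C9–C19 and C19–O bonds of ring B are cut. The (Z)-β-iodoenone A6 (identical with 23) would react with Pd(PPh3)4, CO and Et3N: CO inserts at C9 and the enol oxygen of the C11 ketone captures the acylpalladium, giving A5 (identical with 24).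
- In its favour: two bonds, ring B and the Z-ylidene form in one catalytic step of a well-exercised type. Silyl ethers and ring C are tolerated.
- Against it as the strategic centre: it presupposes ring C with all three stereocentres and the C8–C9 bond. It solves ring B and leaves the harder ring untouched.
- Comparison: as a bond-forming event it is the better step (two bonds against one, catalytic) and its precedent is at least equal. It does not compete with the contraction but complements it, and it is kept as step 16 of the chosen plan, so step economy is the same.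

Key step: step 9

Remarks on the chemistry:
- Abbreviations: TBS = tert-butyldimethylsilyl, TIPS = triisopropylsilyl, PT = 1-phenyl-1H-tetrazol-5-yl, Tf = trifluoromethanesulfonyl, Ms = methanesulfonyl. "DHB" = (2R,6S,7aR)-6-[(TBS)oxy]-4,4,7a-trimethyl-2,4,5,6,7,7a-hexahydro-1-benzofuran-2-yl (rings C/D). "RA" = (4R)-4-[(TBS)oxy]-2,6,6-trimethylcyclohex-1-en-1-yl (ring A).
- Assumption: 1, 8, 17 and 29 are taken as purchasable.
- Lithium and potassium derivatives made by the base named on a Conditions line are treated as activated reactants and carry no number.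
- In 12 the ring fusion is trans because sulfur and oxygen enter by anti addition; C6 becomes trigonal in step 9, so its configuration is not carried into the target.

## Steps

Step 1
Reactants: 1 (4R,6R)-4-hydroxy-2,2,6-trimethylcyclohexan-1-one
Product: 2 (4R,6R)-4-[(TBS)oxy]-2,2,6-trimethylcyclohexan-1-one
Conditions: TBSCl, imidazole, DMF, rt
Reagents that add atoms: tert-butyldimethylsilyl chloride, CC(C)(C)[Si](C)(C)Cl
Why: Imidazole-assisted silylation of the only hydroxyl; neither stereocentre is touched, and the TBS ether should outlast the base, peracid and palladium steps that follow.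

Step 2
Reactants: 2 (4R,6R)-4-[(TBS)oxy]-2,2,6-trimethylcyclohexan-1-one
Product: 3 (4R)-4-[(TBS)oxy]-2,6,6-trimethylcyclohex-1-en-1-yl trifluoromethanesulfonate
Conditions: LiN(i-Pr)2, THF, –78 → 0 °C; PhNTf2, 0 °C → rt
Reagents that add atoms: N-phenylbis(trifluoromethanesulfonimide), O=S(=O)(N(c1ccccc1)S(=O)(=O)C(F)(F)F)C(F)(F)F
Why: Enol triflate formation; the ketone can enolise only toward the methyl-bearing carbon (the other α-carbon is quaternary), so one regioisomer should form. The methyl stereocentre is erased on purpose and C3 is kept.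

Step 3
Reactants: 3 (4R)-4-[(TBS)oxy]-2,6,6-trimethylcyclohex-1-en-1-yl trifluoromethanesulfonate
Product: 4 tert-butyldimethyl{[(1R)-3,5,5-trimethylcyclohex-3-en-1-yl]oxy}silane
Conditions: Pd(OAc)2 (5 mol %), PPh3, HCO2H, n-Bu3N, DMF, 60 °C
Reagents that add atoms: none
Why: Palladium-catalysed formate reduction of an enol triflate (oxidative addition, formate exchange, decarboxylation, reductive elimination) replaces OTf by H without moving the double bond and gives the silyl ether of (R)-β-isophorol.

Step 4
Reactants: 4 tert-butyldimethyl{[(1R)-3,5,5-trimethylcyclohex-3-en-1-yl]oxy}silane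
Product: 6 (1R,2R,5S)-5-[(TBS)oxy]-1,3,3-trimethyl-2-(methylsulfanyl)cyclohexan-1-ol, via S-methylthiiranium tetrafluoroborate 5 (not isolated)
Conditions: Me2S(SMe)BF4, CH2Cl2, –20 °C; then H2O/THF, NaHCO3, 0 °C → rt
Reagents that add atoms: dimethyl(methylthio)sulfonium tetrafluoroborate, C[S+](C)SC.F[B-](F)(F)F; water, O
Why: Hydroxysulfenylation of an alkene: thiiranium ion 5 forms reversibly, and water opens it at the tertiary carbon C5 through a trans-diaxial (Fürst–Plattner) transition state that keeps the silyloxy group equatorial. This should place sulfur on C6 syn and oxygen on C5 anti to the C3 silyloxy group; the oxygen enters intermolecularly, so no endo-mode opening by a sulfur-tethered nucleophile is needed.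

Step 5
Reactants: 6 (1R,2R,5S)-5-[(TBS)oxy]-1,3,3-trimethyl-2-(methylsulfanyl)cyclohexan-1-ol
Product: 7 (1R,2R,5S)-5-[(TBS)oxy]-2-(methanesulfonyl)-1,3,3-trimethylcyclohexan-1-ol
Conditions: mCPBA (2.5 equiv), NaHCO3, CH2Cl2, 0 °C → rt
Reagents that add atoms: 3-chloroperoxybenzoic acid, OOC(=O)c1cccc(Cl)c1
Why: Peracid oxidation of the sulfide through the sulfoxide to the sulfone; no alkene is present, and the tertiary alcohol and silyl ether are inert.

Step 6
Reactants: 7 (1R,2R,5S)-5-[(TBS)oxy]-2-(methanesulfonyl)-1,3,3-trimethylcyclohexan-1-ol; 8 3-(triisopropylsilyl)prop-2-ynal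
Product: 9 (1R,2R,5S)-5-[(TBS)oxy]-2-{[2-hydroxy-4-(TIPS)but-3-yn-1-yl]sulfonyl}-1,3,3-trimethylcyclohexan-1-ol (both carbinol epimers)
Conditions: LiN(i-Pr)2 (2.2 equiv), THF, –78 °C; then 8, –78 °C; NH4Cl aq.
Reagents that add atoms: none
Why: Sulfone aldol addition: the second equivalent of base removes a proton from the S-methyl group (the ring C6–H is shielded by two quaternary neighbours) and the carbanion adds 1,2 to the ynal, forming C7–C8. The carbinol configuration is irrelevant because the next step removes it.

Step 7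
Reactants: 9 (1R,2R,5S)-5-[(TBS)oxy]-2-{[2-hydroxy-4-(TIPS)but-3-yn-1-yl]sulfonyl}-1,3,3-trimethylcyclohexan-1-ol
Product: 11 (1R,2R,5S)-5-[(TBS)oxy]-1,3,3-trimethyl-2-{[(1E)-4-(TIPS)but-1-en-3-yn-1-yl]sulfonyl}cyclohexan-1-ol, via secondary mesylate 10 (not isolated)
Conditions: MsCl, Et3N (5 equiv), CH2Cl2, 0 °C → rt
Reagents that add atoms: none
Why: The secondary propargylic alcohol is mesylated selectively (the tertiary C5–OH is too hindered), and the β-mesyloxy sulfone undergoes E1cB elimination to the conjugated (E)-enynyl sulfone.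

Step 8
Reactants: 11 (1R,2R,5S)-5-[(TBS)oxy]-1,3,3-trimethyl-2-{[(1E)-4-(TIPS)but-1-en-3-yn-1-yl]sulfonyl}cyclohexan-1-ol
Product: 12 (2S,4aR,7S,8aR)-7-[(TBS)oxy]-5,5,8a-trimethyl-2-[(TIPS)ethynyl]octahydro-2H-1,4-benzoxathiine 4,4-dioxide (trans-fused)
Conditions: t-BuOK (0.2 equiv), t-BuOH/THF, 0 °C → rt
Reagents that add atoms: none
Why: 6-endo-trig oxa-Michael addition of the C5 alkoxide to C8 of the vinyl sulfone; C5 and C6 are spectators, so the fusion stays trans. The addition is reversible under alkoxide catalysis, so C8 should be set under thermodynamic control with the ethynyl group equatorial, anti to the axial C5 methyl, which is the required configuration.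

Step 9
Reactants: 12 (2S,4aR,7S,8aR)-7-[(TBS)oxy]-5,5,8a-trimethyl-2-[(TIPS)ethynyl]octahydro-2H-1,4-benzoxathiine 4,4-dioxide
Product: 15 tert-butyldimethyl({(2R,6S,7aR)-4,4,7a-trimethyl-2-[(TIPS)ethynyl]-2,4,5,6,7,7a-hexahydro-1-benzofuran-6-yl}oxy)silane, via C7-bromo sulfone 13 (not isolated), via episulfone 14 (not isolated)
Conditions: KOH/Al2O3, CBr2F2, t-BuOH/CH2Cl2, 0 °C → rt
Reagents that add atoms: none
Why: The supported base removes a proton from the unhindered C7 methylene, and the carbanion takes bromine from CBr2F2 to give 13. A second deprotonation at C6 and intramolecular displacement of bromide (3-exo-tet, inversion at C7) close the thiirane dioxide 14, which loses SO2 cheletropically, so the C6–C7 σ and π bonds form and the six-membered O,S-ring contracts to ring C. The closest known reaction type is the Ramberg–Bäcklund contraction of thiane 1,1-dioxides to cyclopentenes with halogenation in the flask. No stereocentre is created: C6 becomes trigonal, the alkene is necessarily cis within the five-membered ring, and no bond to C5 or C8 is made or broken. The site of halogenation is not critical, because bromination at either α-carbon leads to the same episulfone, and the alkene cannot lie elsewhere because C1 has no hydrogen. The selectivity that matters is kinetic: episulfone closure must outrun β-elimination of the ring oxygen from the C7 carbanion and a second bromination at C7. The heterogeneous base keeps the carbanion concentration low, and a ring opened by retro-oxa-Michael reaction can close again to the same equatorial C8 epimer, which should secure this. The TIPS-alkyne and the TBS ether are inert to KOH on alumina.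

Step 10
Reactants: 15 tert-butyldimethyl({(2R,6S,7aR)-4,4,7a-trimethyl-2-[(TIPS)ethynyl]-2,4,5,6,7,7a-hexahydro-1-benzofuran-6-yl}oxy)silane
Product: 16 tert-butyl{[(2R,6S,7aR)-2-ethynyl-4,4,7a-trimethyl-2,4,5,6,7,7a-hexahydro-1-benzofuran-6-yl]oxy}dimethylsilane
Conditions: Bu4NF (1.05 equiv), THF, –20 → 0 °C
Reagents that add atoms: none
Why: Protodesilylation of the alkyne; fluoride cleaves the C(sp)–Si bond much faster than the secondary TBS ether at low temperature with one equivalent of reagent.

Step 11
Reactants: 17 (2E)-3-methylpent-2-en-4-yn-1-ol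
Product: 18 tert-butyldimethyl{[(2E)-3-methylpent-2-en-4-yn-1-yl]oxy}silane
Conditions: TBSCl, imidazole, CH2Cl2, rt
Reagents that add atoms: tert-butyldimethylsilyl chloride, CC(C)(C)[Si](C)(C)Cl
Why: Standard silylation of the primary allylic alcohol; the E geometry of the future C13=C14 bond is carried in unchanged.

Step 12
Reactants: 18 tert-butyldimethyl{[(2E)-3-methylpent-2-en-4-yn-1-yl]oxy}silane
Product: 20 (3E)-5-[(TBS)oxy]-3-methylpent-3-enal, via dienyl(dicyclohexyl)borane 19 (not isolated)
Conditions: Cy2BH, THF, 0 °C; then H2O2, pH 7 phosphate buffer, 0 °C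
Reagents that add atoms: hydrogen peroxide, OO
Why: Hydroboration–oxidation of a terminal alkyne: the bulky dialkylborane adds once, anti-Markovnikov and syn, and leaves the trisubstituted alkene alone. Buffered oxidation of the alkenyl–boron bond gives the enol, which tautomerises to the β,γ-unsaturated aldehyde with the (E)-alkene intact.

Step 13
Reactants: 16 tert-butyl{[(2R,6S,7aR)-2-ethynyl-4,4,7a-trimethyl-2,4,5,6,7,7a-hexahydro-1-benzofuran-6-yl]oxy}dimethylsilane; 20 (3E)-5-[(TBS)oxy]-3-methylpent-3-enal
Product: 21 (5E)-7-[(TBS)oxy]-1-(DHB)-5-methylhept-5-en-1-yn-3-ol (both carbinol epimers)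
Conditions: n-BuLi (1.0 equiv), THF, –78 °C; then 20, –78 °C; NH4Cl aq.
Reagents that add atoms: none
Why: 1,2-Addition of the lithium acetylide of 16 to the aldehyde forms C10–C11; the acetylenic proton is far more acidic than the C8–H, and the new carbinol centre is oxidised in the next step.

Step 14
Reactants: 21 (5E)-7-[(TBS)oxy]-1-(DHB)-5-methylhept-5-en-1-yn-3-ol
Product: 22 (5E)-7-[(TBS)oxy]-1-(DHB)-5-methylhept-5-en-1-yn-3-one
Conditions: Dess–Martin periodinane, NaHCO3, CH2Cl2, 0 °C → rt
Reagents that add atoms: none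
Why: Buffered Dess–Martin oxidation of the propargylic alcohol to the ynone under near-neutral conditions that should leave the β,γ-double bond and the C8 centre in place.

Step 15
Reactants: 22 (5E)-7-[(TBS)oxy]-1-(DHB)-5-methylhept-5-en-1-yn-3-one
Product: 23 (1Z,5E)-7-[(TBS)oxy]-1-(DHB)-1-iodo-5-methylhepta-1,5-dien-3-one
Conditions: NaI, AcOH, MeCN, rt, dark
Reagents that add atoms: sodium iodide, [Na+].[I-]
Why: Hydroiodination of an electron-poor alkyne: iodide adds to C9 in conjugate fashion and the allenol is protonated anti to iodine, which gives the (Z)-β-iodoenone under kinetic control, with iodine on the carbon that must carry C19.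

Step 16
Reactants: 23 (1Z,5E)-7-[(TBS)oxy]-1-(DHB)-1-iodo-5-methylhepta-1,5-dien-3-one
Product: 24 (5Z)-5-{(2E)-4-[(TBS)oxy]-2-methylbut-2-en-1-ylidene}-3-(DHB)furan-2(5H)-one
Conditions: Pd(PPh3)4 (5 mol %), CO (1 atm), Et3N, MeCN, 50 °C
Reagents that add atoms: carbon monoxide, [C-]#[O+]
Why: Carbonylative lactonization of a (Z)-β-iodoenone: zerovalent palladium inserts into C9–I, CO inserts, and the enol oxygen of the C11 ketone (enolised toward the doubly activated C12 methylene) captures the acylpalladium, which closes ring B and creates C11=C12. The (Z)-ylidene, with C13 syn to the ring oxygen, is the less hindered and thermodynamically preferred isomer.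

Step 17
Reactants: 24 (5Z)-5-{(2E)-4-[(TBS)oxy]-2-methylbut-2-en-1-ylidene}-3-(DHB)furan-2(5H)-one
Product: 25 (5Z)-5-[(2E)-4-hydroxy-2-methylbut-2-en-1-ylidene]-3-(DHB)furan-2(5H)-one
Conditions: HF·pyridine, pyridine, THF, 0 °C
Reagents that add atoms: none
Why: Selective desilylation: buffered HF·pyridine should remove the unhindered primary allylic TBS ether much faster than the secondary one on ring D.

Step 18
Reactants: 25 (5Z)-5-[(2E)-4-hydroxy-2-methylbut-2-en-1-ylidene]-3-(DHB)furan-2(5H)-one
Product: 26 (2E,4Z)-4-[4-(DHB)-5-oxofuran-2(5H)-ylidene]-3-methylbut-2-enal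
Conditions: MnO2, CH2Cl2, rt
Reagents that add atoms: none
Why: MnO2 oxidises the allylic alcohol to the conjugated aldehyde under neutral heterogeneous conditions that the ylidenebutenolide tolerates.

Step 19
Reactants: 3 (4R)-4-[(TBS)oxy]-2,6,6-trimethylcyclohex-1-en-1-yl trifluoromethanesulfonate; 17 (2E)-3-methylpent-2-en-4-yn-1-ol
Product: 27 (2E)-5-(RA)-3-methylpent-2-en-4-yn-1-ol
Conditions: Pd(PPh3)4 (5 mol %), CuI (10 mol %), i-Pr2NH, DMF, 50 °C
Reagents that add atoms: none
Why: Sonogashira coupling of the enol triflate with the terminal enyne forms C6'–C7' and installs the 7',8'-didehydro ring A unit; the free alcohol is tolerated and the E geometry comes from 17.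

Step 20
Reactants: 27 (2E)-5-(RA)-3-methylpent-2-en-4-yn-1-ol
Product: 28 (2E)-5-(RA)-3-methylpent-2-en-4-ynal
Conditions: MnO2, CH2Cl2, rt
Reagents that add atoms: none
Why: Chemoselective allylic oxidation to the enynal; the silyl ether and the enyne are inert.

Step 21
Reactants: 28 (2E)-5-(RA)-3-methylpent-2-en-4-ynal; 29 ethyl 2-(diethoxyphosphoryl)acetate
Product: 30 ethyl (2E,4E)-7-(RA)-5-methylhepta-2,4-dien-6-ynoate
Conditions: NaH, THF, 0 °C (29); then 28, 0 °C → rt
Reagents that add atoms: none
Why: Horner–Wadsworth–Emmons olefination with a stabilised phosphonate should give the (E)-C11'=C12' bond.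

Step 22
Reactants: 30 ethyl (2E,4E)-7-(RA)-5-methylhepta-2,4-dien-6-ynoate
Product: 31 (2E,4E)-7-(RA)-5-methylhepta-2,4-dien-6-yn-1-ol
Conditions: i-Bu2AlH (2.2 equiv), CH2Cl2, –78 °C; aqueous potassium sodium tartrate
Reagents that add atoms: none
Why: 1,2-Reduction of the dienoate to the allylic alcohol at low temperature; the conjugated alkenes and the alkyne are not reduced.

Step 23
Reactants: 31 (2E,4E)-7-(RA)-5-methylhepta-2,4-dien-6-yn-1-ol
Product: 32 5-{[(2E,4E)-7-(RA)-5-methylhepta-2,4-dien-6-yn-1-yl]sulfanyl}-1-phenyl-1H-tetrazole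
Conditions: 1-phenyl-1H-tetrazole-5-thiol, PPh3, DIAD, THF, 0 °C
Reagents that add atoms: 1-phenyl-1H-tetrazole-5-thiol, Sc1nnnn1-c1ccccc1
Why: Mitsunobu thioetherification of the primary allylic alcohol with the acidic heteroaryl thiol, by SN2 displacement at C15'.

Step 24
Reactants: 32 5-{[(2E,4E)-7-(RA)-5-methylhepta-2,4-dien-6-yn-1-yl]sulfanyl}-1-phenyl-1H-tetrazole
Product: 33 5-{[(2E,4E)-7-(RA)-5-methylhepta-2,4-dien-6-yn-1-yl]sulfonyl}-1-phenyl-1H-tetrazole
Conditions: (NH4)6Mo7O24·4H2O (10 mol %), 30% H2O2, EtOH, 0 °C → rt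
Reagents that add atoms: hydrogen peroxide, OO
Why: Molybdate-catalysed peroxide oxidation of the heteroaryl sulfide to the sulfone, chemoselective for sulfur over the conjugated alkenes and the alkyne.

Step 25
Reactants: 33 5-{[(2E,4E)-7-(RA)-5-methylhepta-2,4-dien-6-yn-1-yl]sulfonyl}-1-phenyl-1H-tetrazole; 26 (2E,4Z)-4-[4-(DHB)-5-oxofuran-2(5H)-ylidene]-3-methylbut-2-enal
Product: 35 3,3'-bis-O-TBS ether of the target (all-E chain, Z-ylidene), via (15Z)-isomer 34 (not isolated)
Conditions: KN(SiMe3)2, THF, –78 °C (33); then 26, –78 °C; then C6H6, rt, daylight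
Reagents that add atoms: none
Why: Julia–Kocienski olefination: the allylic sulfonyl carbanion adds to the aldehyde, and Smiles rearrangement with loss of SO2 and the tetrazolone forms C15=C15'. The (15Z)-isomer that is expected alongside the E-product is the unhindered central cis form of such polyenes and should isomerise to all-E on standing in light.

Step 26
Reactants: 35 3,3'-bis-O-TBS ether of the target
Product: 36 CNP0300047.2, (5Z)-3-[(2R,6S,7aR)-6-hydroxy-4,4,7a-trimethyl-2,4,5,6,7,7a-hexahydro-1-benzofuran-2-yl]-5-{(2E,4E,6E,8E)-11-[(4R)-4-hydroxy-2,6,6-trimethylcyclohex-1-en-1-yl]-2,9-dimethylundeca-2,4,6,8-tetraen-10-yn-1-ylidene}furan-2(5H)-one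
Conditions: HF·pyridine, pyridine, THF, 0 °C → rt, dark
Reagents that add atoms: none
Why: Fluoride-mediated cleavage of both secondary TBS ethers under pyridine-buffered conditions that should spare the ylidenebutenolide, the polyenyne and the allylic ethers of ring C.

## Compound list

1 | (4R,6R)-4-hydroxy-2,2,6-trimethylcyclohexan-1-one | O=C1C(C)(C)C[C@H](O)C[C@H]1C | starting material
2 | (4R,6R)-4-[(TBS)oxy]-2,2,6-trimethylcyclohexan-1-one | O=C1C(C)(C)C[C@H](O[Si](C)(C)C(C)(C)C)C[C@H]1C | intermediate
3 | (4R)-4-[(TBS)oxy]-2,6,6-trimethylcyclohex-1-en-1-yl trifluoromethanesulfonate | CC1=C(OS(=O)(=O)C(F)(F)F)C(C)(C)C[C@H](O[Si](C)(C)C(C)(C)C)C1 | intermediate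
4 | tert-butyldimethyl{[(1R)-3,5,5-trimethylcyclohex-3-en-1-yl]oxy}silane | CC1=CC(C)(C)C[C@H](O[Si](C)(C)C(C)(C)C)C1 | intermediate
5 | 4-[(TBS)oxy]-2,2,6,7-tetramethyl-7-thiabicyclo[4.1.0]heptan-7-ium tetrafluoroborate, sulfur syn to the silyloxy group | C[S+]1[C@@H]2C(C)(C)C[C@H](O[Si](C)(C)C(C)(C)C)C[C@]12C.F[B-](F)(F)F | intermediate (not isolated)
6 | (1R,2R,5S)-5-[(TBS)oxy]-1,3,3-trimethyl-2-(methylsulfanyl)cyclohexan-1-ol | CS[C@@H]1C(C)(C)C[C@H](O[Si](C)(C)C(C)(C)C)C[C@@]1(C)O | intermediate
7 | (1R,2R,5S)-5-[(TBS)oxy]-2-(methanesulfonyl)-1,3,3-trimethylcyclohexan-1-ol | CS(=O)(=O)[C@@H]1C(C)(C)C[C@H](O[Si](C)(C)C(C)(C)C)C[C@@]1(C)O | intermediate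
8 | 3-(triisopropylsilyl)prop-2-ynal | O=CC#C[Si](C(C)C)(C(C)C)C(C)C | starting material
9 | (1R,2R,5S)-5-[(TBS)oxy]-2-{[2-hydroxy-4-(TIPS)but-3-yn-1-yl]sulfonyl}-1,3,3-trimethylcyclohexan-1-ol, both carbinol epimers | CC(C)[Si](C(C)C)(C(C)C)C#CC(O)CS(=O)(=O)[C@@H]1C(C)(C)C[C@H](O[Si](C)(C)C(C)(C)C)C[C@@]1(C)O | intermediate
10 | methanesulfonate of the secondary alcohol of 9 | CC(C)[Si](C(C)C)(C(C)C)C#CC(OS(C)(=O)=O)CS(=O)(=O)[C@@H]1C(C)(C)C[C@H](O[Si](C)(C)C(C)(C)C)C[C@@]1(C)O | intermediate (not isolated)
11 | (1R,2R,5S)-5-[(TBS)oxy]-1,3,3-trimethyl-2-{[(1E)-4-(TIPS)but-1-en-3-yn-1-yl]sulfonyl}cyclohexan-1-ol | CC(C)[Si](C(C)C)(C(C)C)C#C/C=C/S(=O)(=O)[C@@H]1C(C)(C)C[C@H](O[Si](C)(C)C(C)(C)C)C[C@@]1(C)O | intermediate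
12 | (2S,4aR,7S,8aR)-7-[(TBS)oxy]-5,5,8a-trimethyl-2-[(TIPS)ethynyl]octahydro-2H-1,4-benzoxathiine 4,4-dioxide, trans-fused | CC(C)[Si](C(C)C)(C(C)C)C#C[C@H]1CS(=O)(=O)[C@@H]2C(C)(C)C[C@H](O[Si](C)(C)C(C)(C)C)C[C@@]2(C)O1 | intermediate
13 | 3-bromo derivative of 12 (bromine on C7, configuration there not defined) | CC(C)[Si](C(C)C)(C(C)C)C#C[C@H]1C(Br)S(=O)(=O)[C@@H]2C(C)(C)C[C@H](O[Si](C)(C)C(C)(C)C)C[C@@]2(C)O1 | intermediate (not isolated)
14 | thiirane 1,1-dioxide bridging C6 and C7 of the tetrahydrofuran-fused cyclohexane (configuration at C6 and C7 not defined) | CC(C)[Si](C(C)C)(C(C)C)C#C[C@H]1C2C3(C(C)(C)C[C@H](O[Si](C)(C)C(C)(C)C)C[C@@]3(C)O1)S2(=O)=O | intermediate (not isolated)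
15 | tert-butyldimethyl({(2R,6S,7aR)-4,4,7a-trimethyl-2-[(TIPS)ethynyl]-2,4,5,6,7,7a-hexahydro-1-benzofuran-6-yl}oxy)silane | CC(C)[Si](C(C)C)(C(C)C)C#C[C@H]1C=C2C(C)(C)C[C@H](O[Si](C)(C)C(C)(C)C)C[C@@]2(C)O1 | intermediate
16 | tert-butyl{[(2R,6S,7aR)-2-ethynyl-4,4,7a-trimethyl-2,4,5,6,7,7a-hexahydro-1-benzofuran-6-yl]oxy}dimethylsilane | C#C[C@H]1C=C2C(C)(C)C[C@H](O[Si](C)(C)C(C)(C)C)C[C@@]2(C)O1 | intermediate
17 | (2E)-3-methylpent-2-en-4-yn-1-ol | C#C/C(C)=C/CO | starting material
18 | tert-butyldimethyl{[(2E)-3-methylpent-2-en-4-yn-1-yl]oxy}silane | C#C/C(C)=C/CO[Si](C)(C)C(C)(C)C | intermediate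
19 | dicyclohexyl{(1E,3E)-5-[(TBS)oxy]-3-methylpenta-1,3-dien-1-yl}borane | C1CCCCC1B(/C=C/C(C)=C/CO[Si](C)(C)C(C)(C)C)C1CCCCC1 | intermediate (not isolated)
20 | (3E)-5-[(TBS)oxy]-3-methylpent-3-enal | O=CC/C(C)=C/CO[Si](C)(C)C(C)(C)C | intermediate
21 | (5E)-7-[(TBS)oxy]-1-(DHB)-5-methylhept-5-en-1-yn-3-ol, both carbinol epimers | CC(C)(C)[Si](C)(C)OC/C=C(C)/CC(O)C#C[C@H]1C=C2C(C)(C)C[C@H](O[Si](C)(C)C(C)(C)C)C[C@@]2(C)O1 | intermediate
22 | (5E)-7-[(TBS)oxy]-1-(DHB)-5-methylhept-5-en-1-yn-3-one | CC(C)(C)[Si](C)(C)OC/C=C(C)/CC(=O)C#C[C@H]1C=C2C(C)(C)C[C@H](O[Si](C)(C)C(C)(C)C)C[C@@]2(C)O1 | intermediate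
23 | (1Z,5E)-7-[(TBS)oxy]-1-(DHB)-1-iodo-5-methylhepta-1,5-dien-3-one | CC(C)(C)[Si](C)(C)OC/C=C(C)/CC(=O)/C=C(I)/[C@H]1C=C2C(C)(C)C[C@H](O[Si](C)(C)C(C)(C)C)C[C@@]2(C)O1 | intermediate
24 | (5Z)-5-{(2E)-4-[(TBS)oxy]-2-methylbut-2-en-1-ylidene}-3-(DHB)furan-2(5H)-one | CC(C)(C)[Si](C)(C)OC/C=C(C)/C=C1/C=C([C@H]2C=C3C(C)(C)C[C@H](O[Si](C)(C)C(C)(C)C)C[C@@]3(C)O2)C(=O)O1 | intermediate
25 | (5Z)-5-[(2E)-4-hydroxy-2-methylbut-2-en-1-ylidene]-3-(DHB)furan-2(5H)-one | OC/C=C(C)/C=C1/C=C([C@H]2C=C3C(C)(C)C[C@H](O[Si](C)(C)C(C)(C)C)C[C@@]3(C)O2)C(=O)O1 | intermediate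
26 | (2E,4Z)-4-[4-(DHB)-5-oxofuran-2(5H)-ylidene]-3-methylbut-2-enal | O=C/C=C(C)/C=C1/C=C([C@H]2C=C3C(C)(C)C[C@H](O[Si](C)(C)C(C)(C)C)C[C@@]3(C)O2)C(=O)O1 | intermediate
27 | (2E)-5-(RA)-3-methylpent-2-en-4-yn-1-ol | CC1=C(C#C/C(C)=C/CO)C(C)(C)C[C@H](O[Si](C)(C)C(C)(C)C)C1 | intermediate
28 | (2E)-5-(RA)-3-methylpent-2-en-4-ynal | CC1=C(C#C/C(C)=C/C=O)C(C)(C)C[C@H](O[Si](C)(C)C(C)(C)C)C1 | intermediate
29 | ethyl 2-(diethoxyphosphoryl)acetate | CCOC(=O)CP(=O)(OCC)OCC | starting material
30 | ethyl (2E,4E)-7-(RA)-5-methylhepta-2,4-dien-6-ynoate | CC1=C(C#C/C(C)=C/C=C/C(=O)OCC)C(C)(C)C[C@H](O[Si](C)(C)C(C)(C)C)C1 | intermediate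
31 | (2E,4E)-7-(RA)-5-methylhepta-2,4-dien-6-yn-1-ol | CC1=C(C#C/C(C)=C/C=C/CO)C(C)(C)C[C@H](O[Si](C)(C)C(C)(C)C)C1 | intermediate
32 | 5-{[(2E,4E)-7-(RA)-5-methylhepta-2,4-dien-6-yn-1-yl]sulfanyl}-1-phenyl-1H-tetrazole | CC1=C(C#C/C(C)=C/C=C/CSc2nnnn2-c2ccccc2)C(C)(C)C[C@H](O[Si](C)(C)C(C)(C)C)C1 | intermediate
33 | 5-{[(2E,4E)-7-(RA)-5-methylhepta-2,4-dien-6-yn-1-yl]sulfonyl}-1-phenyl-1H-tetrazole | CC1=C(C#C/C(C)=C/C=C/CS(=O)(=O)c2nnnn2-c2ccccc2)C(C)(C)C[C@H](O[Si](C)(C)C(C)(C)C)C1 | intermediate
34 | (15Z)-isomer of 35 (cis at the new C15=C15' bond) | CC1=C(C#C/C(C)=C/C=C/C=C\C=C(C)\C=C2\C=C([C@H]3C=C4C(C)(C)C[C@H](O[Si](C)(C)C(C)(C)C)C[C@@]4(C)O3)C(=O)O2)C(C)(C)C[C@H](O[Si](C)(C)C(C)(C)C)C1 | intermediate (not isolated)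
35 | 3,3'-bis-O-TBS ether of the target (all-E chain, Z-ylidene) | CC1=C(C#C/C(C)=C/C=C/C=C/C=C(C)/C=C2/C=C([C@H]3C=C4C(C)(C)C[C@H](O[Si](C)(C)C(C)(C)C)C[C@@]4(C)O3)C(=O)O2)C(C)(C)C[C@H](O[Si](C)(C)C(C)(C)C)C1 | intermediate
36 | CNP0300047.2, (5Z)-3-[(2R,6S,7aR)-6-hydroxy-4,4,7a-trimethyl-2,4,5,6,7,7a-hexahydro-1-benzofuran-2-yl]-5-{(2E,4E,6E,8E)-11-[(4R)-4-hydroxy-2,6,6-trimethylcyclohex-1-en-1-yl]-2,9-dimethylundeca-2,4,6,8-tetraen-10-yn-1-ylidene}furan-2(5H)-one | CC1=C(C#C/C(C)=C/C=C/C=C/C=C(C)/C=C2/C=C([C@H]3C=C4C(C)(C)C[C@H](O)C[C@@]4(C)O3)C(=O)O2)C(C)(C)C[C@H](O)C1 | target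

## Step count and least certain steps

Total step count: 26. Longest linear sequence: 18 steps (steps 1–10, 13–18, 25 and 26, from 1).

Step 9 (key step). The most likely failure is ring opening: the C7 carbanion can expel the ring oxygen from C8 (retro-oxa-Michael) faster than it is brominated. Strain favours this, because a chair of ring D with sulfur and oxygen both equatorial would put the C1 methyl, the C3 silyloxy group and the C5 methyl syn-axial, so the trans-fused bicycle must twist. A second failure is slow deprotonation at C6, whose hydrogen is axial and flanked by two quaternary carbons, which would allow a second bromination at C7. Fallback: set out from 11 and install the halogen before the ring is closed. α-Lithiation of the vinyl sulfone (LiN(i-Pr)2, 2.2 equiv, THF, –78 °C) and quenching with BrCCl2CCl2Br should give the (Z)-α-bromovinyl sulfone F1. With t-BuOK in t-BuOH/THF the C5 alkoxide adds to C8, the α-bromo sulfone 13 so formed is deprotonated at C6 and contracts through 14 (a Michael-induced Ramberg–Bäcklund sequence), and the route is rejoined at 15.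

Step 8. Ring closure may be incomplete or reversible because of the strain named above, and the potassium alkoxide of 11 could fragment by retro-aldol cleavage of C5–C6 before it cyclises. Fallback: set out from 11 and use fully equilibrating conditions (t-BuOK, 1 equiv, t-BuOH/THF, rt), so that C6, which is α to the sulfonyl group, epimerises. Closure then occurs in the cis-fused series, where ring D keeps a chair with oxygen axial and sulfur equatorial, and should give the cis-fused oxathiane dioxide F2 with the ethynyl group again equatorial. F2 has an equatorial C6–H aligned with the C7 position for 1,3-elimination and is contracted under the conditions of step 9. Because C6 becomes trigonal, the route is rejoined at 15.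

Step 4. Facial selectivity may be poor, the thiiranium ion may lose a proton to give an allylic sulfide, or water may open it at C6. Fallback: set out from 4 and use a halohydrin route. NBS in H2O/THF at 0 °C should give the bromohydrin F3 (OH on C5 anti to the silyloxy group, Br on C6, trans-diaxial). K2CO3 in MeOH closes the epoxide F4, and NaSMe in DMF at 60 °C opens it at the secondary carbon C6 with inversion, rejoining the route at 6.

Step 25. The olefination may give mainly the 15Z isomer with incomplete isomerisation, or the carbanion may attack the butenolide instead of the aldehyde. Fallback: set out from 31 and use a phosphonate. CBr4/PPh3 gives the allylic bromide F5, heating with P(OEt)3 gives the diethyl phosphonate F6, and Horner–Wadsworth–Emmons reaction of F6 with 26 (NaN(SiMe3)2, THF, –78 → 0 °C), which is normally E-selective for allylic phosphonates and enals, rejoins the route at 35.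

Step 13. The acetylide may act as a base: enolisation of the β,γ-unsaturated aldehyde would return 16 and move the double bond of 20 into conjugation. Fallback: set out from 20 and change the electrophile to an acyl donor. NaClO2/NaH2PO4/2-methylbut-2-ene oxidation gives the acid F7, and coupling with MeNHOMe·HCl (EDC·HCl, i-Pr2NEt) gives the Weinreb amide F8. The lithium acetylide of 16 adds to F8 to give the ynone directly, so the route is rejoined at 22 and step 14 is skipped.

## Further compounds

F1 | step 9 | (1R,2R,5S)-2-{[(1Z)-1-bromo-4-(TIPS)but-1-en-3-yn-1-yl]sulfonyl}-5-[(TBS)oxy]-1,3,3-trimethylcyclohexan-1-ol | CC(C)[Si](C(C)C)(C(C)C)C#C/C=C(Br)/S(=O)(=O)[C@@H]1C(C)(C)C[C@H](O[Si](C)(C)C(C)(C)C)C[C@@]1(C)O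
F2 | step 8 | (2S,4aS,7S,8aR)-7-[(TBS)oxy]-5,5,8a-trimethyl-2-[(TIPS)ethynyl]octahydro-2H-1,4-benzoxathiine 4,4-dioxide, cis-fused C6 epimer of 12 | CC(C)[Si](C(C)C)(C(C)C)C#C[C@H]1CS(=O)(=O)[C@H]2C(C)(C)C[C@H](O[Si](C)(C)C(C)(C)C)C[C@@]2(C)O1
F3 | step 4 | 2-bromo-5-[(TBS)oxy]-1,3,3-trimethylcyclohexan-1-ol, OH anti and Br syn to the silyloxy group | Br[C@@H]1C(C)(C)C[C@H](O[Si](C)(C)C(C)(C)C)C[C@@]1(C)O
F4 | step 4 | 5,6-epoxide of 4 with the oxirane oxygen anti to the silyloxy group | CC1(C)C[C@H](O[Si](C)(C)C(C)(C)C)C[C@@]2(C)O[C@@H]12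
F5 | step 25 | (2E,4E)-1-bromo-7-(RA)-5-methylhepta-2,4-dien-6-yne | CC1=C(C#C/C(C)=C/C=C/CBr)C(C)(C)C[C@H](O[Si](C)(C)C(C)(C)C)C1
F6 | step 25 | diethyl [(2E,4E)-7-(RA)-5-methylhepta-2,4-dien-6-yn-1-yl]phosphonate | CC1=C(C#C/C(C)=C/C=C/CP(=O)(OCC)OCC)C(C)(C)C[C@H](O[Si](C)(C)C(C)(C)C)C1
F7 | step 13 | (3E)-5-[(TBS)oxy]-3-methylpent-3-enoic acid | OC(=O)C/C(C)=C/CO[Si](C)(C)C(C)(C)C
F8 | step 13 | (3E)-5-[(TBS)oxy]-N-methoxy-N,3-dimethylpent-3-enamide | CON(C)C(=O)C/C(C)=C/CO[Si](C)(C)C(C)(C)C
A1 | alternative 1 | 3-[(2R,6S,7aR)-6-hydroxy-4,4,7a-trimethyl-2,4,5,6,7,7a-hexahydro-1-benzofuran-2-yl]furan-2(5H)-one | O=C1OCC=C1[C@H]2C=C3C(C)(C)C[C@H](O)C[C@@]3(C)O2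
A2 | alternative 1 | 3-{2-[(2R,4S)-2,4-dihydroxy-2,6,6-trimethylcyclohexylidene]ethenyl}furan-2(5H)-one, allene axis with the butenolide anti to the C5 methyl | O=C1OCC=C1C=[C@]=C1C(C)(C)C[C@H](O)C[C@@]1(C)O
A3 | alternative 2 | (2R,7aR)-4,4,7a-trimethyl-2-[(trimethylsilyl)ethynyl]-2,4,7,7a-tetrahydro-1-benzofuran-6(5H)-one | C[Si](C)(C)C#C[C@H]2C=C3C(C)(C)CC(=O)C[C@@]3(C)O2
A4 | alternative 2 | (4Z)-4-[(2R)-2-hydroxy-4-(trimethylsilyl)but-3-yn-1-ylidene]-3,5,5-trimethylcyclohex-2-en-1-one | C[Si](C)(C)C#C[C@H](O)/C=C1\C(C)=CC(=O)CC1(C)C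
A5 | alternative 3 | (5Z)-5-{(2E)-4-[(TBS)oxy]-2-methylbut-2-en-1-ylidene}-3-(DHB)furan-2(5H)-one, identical with 24 | CC(C)(C)[Si](C)(C)OC/C=C(C)/C=C1/C=C([C@H]2C=C3C(C)(C)C[C@H](O[Si](C)(C)C(C)(C)C)C[C@@]3(C)O2)C(=O)O1
A6 | alternative 3 | (1Z,5E)-7-[(TBS)oxy]-1-(DHB)-1-iodo-5-methylhepta-1,5-dien-3-one, identical with 23 | CC(C)(C)[Si](C)(C)OC/C=C(C)/CC(=O)/C=C(I)/[C@H]1C=C2C(C)(C)C[C@H](O[Si](C)(C)C(C)(C)C)C[C@@]2(C)O1
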